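## The problem

The target 27 is a (2S)-flavanone. Its phloroglucinol-type ring A is fused through O1 and the C4 ketone to ring C, C2 carries a 3,4-dihydroxy-5-methoxyphenyl ring B, and C6 carries a geranyl chain between the 5- and 7-hydroxyls. Three things have to be decided by the route: the chain must sit on C6 and not on C8, the C2''=C3'' alkene must be E, and C2 must be S. C6 and C8 are both flanked by oxygen, so closing a free 2',4',6'-trihydroxychalcone does not tell them apart. C2 is the only stereocenter and lies far from the chain, so nothing in the molecule can relay to it: a catalyst must set it, and the alkene geometry must come from the reaction that makes the alkene. C2 is lost by retro-oxa-Michael opening to the chalcone, fastest under base once the 5-OH is free. The two trisubstituted alkenes are protonated easily and can then be trapped by the neighbouring phenols, which rules out strong acid, hydrogenolysis and electrophilic halogen late in the route. The C2''=C3'' alkene, with a methyl on C3'' and the C4''–C5'' ethylene link behind it, is the product pattern of a Claisen rearrangement of a 2-methylallylic alcohol whose carbinol carbon is C2''. Ring A is symmetric about the C6···C8a axis, so a chain placed para to one distinguished oxygen (the future O1) must end up on C6.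

## Retrosynthesis

**27 ⇒ 26.** The four aryl O–CH2OMe bonds are cut last. MOM ethers are used on all four phenols because ring A needs them anyway as directing groups, and one mild acid step then unmasks everything. Benzyl ethers would need hydrogenolysis and methyl ethers a boron halide, neither compatible with the chain or the C5' methyl ether. The precursor 26 has no free 5-OH, which is what protects C2 until the end. The forward step needs an acid mild enough to leave the alkenes alone.

**26 ⇒ 20 + 25.** The C2–C1' bond is cut, giving the flat, achiral chromone 20 and the arylboronic acid 25. The neighbouring cut, O1–C2 by oxa-Michael closure of a 2'-hydroxychalcone, is reversible and gives racemic material. Etherification at a benzylic alcohol bearing three donor oxygens risks ionization. Conjugate arylation of the chromone makes C2 irreversibly under nearly neutral conditions. The forward reaction asks a chiral monovalent-rhodium catalyst for face selection on an electron-rich enone, with tolerance of acetals and alkenes.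

**20 ⇒ 17 ⇒ 16 ⇒ 15.** Ring C is taken apart carbon by carbon: O1–C2 (6-endo closure of the ynone 18 through the enaminone 19), C3–C4 (ethynyl Grignard addition to the salicylaldehyde 16, then oxidation of 17), and C4–C4a (ortho-formylation of the phenol 15). Phenol 15 has a mirror plane through C1 and C4, so its two ortho positions are the same and only one aldehyde can form. Formylation through the magnesium phenoxide is preferred to Friedel–Crafts acylation (acid, fatal to MOM ethers and the chain) and to ring lithiation (the benzylic–allylic CH2 of the chain is acidic). The precursor 15 is a ring A that carries only the chain.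

**15 ⇒ 14 ⇒ 13 ⇒ 12.** The silyl ether on the future O1 is restored (14), the C6''=C7'' alkene is cut by a Wittig disconnection to the aldehyde 13, and 13 is traced to the ester 12. The terminal alkene carries two identical methyl groups, so the Wittig reaction needs no geometric control; only C2''=C3'' does, and that alkene is already in 12.

**12 ⇒ 9 + 10.** This is the key cut: the C4''–C5'' bond and the C2''=C3'' alkene are traced to the racemic 2-methylallylic alcohol 9 and triethyl orthoacetate 10. Direct alkylation of the aryllithium 5 with a ready-made C10 allylic electrophile would be shorter, but it leaves the geometry to the purity of a purchased allylic halide and to SN2 against SN2' attack. The rearrangement sets the E alkene itself and builds the chain from C2, C3 and C2 pieces. The precursor 9 has no alkene geometry, and its one stereocenter is consumed. The forward step must be E-selective and must spare the MOM and silyl ethers.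

**9 ⇒ 7 + 8; 7 ⇒ 6 ⇒ 3 + 4.** C2''–C3'' is cut to the arylacetaldehyde 7 and isopropenylmagnesium bromide 8. The aryl–C1'' bond is cut to the aryllithium 5 (from 3) and ethylene oxide 4, with an oxidation (6 to 7) in between. Lithiation of 3 goes to the carbon between the two MOM ethers, which is para to the silyl ether. This fixes the later C6 position before any other ring exists.

**3 ⇒ 2 ⇒ 1.** The two MOM ethers and the silyl ether are removed in turn. The only desymmetrization is the statistical monosilylation of phloroglucinol 1, run with the cheap triol in excess.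

**25 ⇒ 23 ⇒ 22 ⇒ 21.** Boron must sit para to the central oxygen of ring B, a position that electrophilic substitution of a 1,2,3-trioxygenated benzene does not reach. The route therefore starts from the commercial bromide 21, in which bromine is already para to the phenol. The formyl group is turned into the second hydroxyl (22), both are protected (23), and bromine is exchanged for boron through the aryllithium 24.

## Roads not taken

**Alternative 1:** Ring A is built last by cutting C7–C8. The precursor is a 2-aryl-2,3-dihydropyran-4-one that already holds C2 and ring B, with a methyl group on the future C8 and an acyl side chain that carries the geranyl group and ends in a methyl ester. Mg(OMe)2 would deprotonate the vinylogous methyl group, and the carbanion would close onto the ester and aromatize with loss of methanol to the 5,7-dihydroxyflavanone A1.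
- Merits: the chain is on C6 by construction, its geometry is bought with the chain, ring A needs no protecting groups, and C2 could come from a catalytic hetero-Diels–Alder reaction.
- Weak points: the carbon between the two carbonyls of the side chain is the most acidic site, so the closure must run through a dianion on a β-tricarbonyl that can also cleave by retro-Claisen reaction. C2 sits β to a carbonyl through O1 in alkoxide base, and A1 itself is a 5-hydroxyflavanone in methoxide, exactly the conditions under which flavanones open to chalcones and racemize.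
- Comparison: this road is shorter in chain supply and protecting groups. The chosen plan sets against it close precedent for every step and a C2 center made late, without base, on a substrate with no free 5-OH.

**Alternative 2:** The cut is C1''–C2''. Zirconium-catalysed methylalumination of a terminal enyne gives the (E)-alkenylalane A4, and Ni(PPh3)4 (zerovalent nickel) couples it with the chloromethyl chromone A3 to give A2, the same compound as chromone 20.
- Merits: the route is convergent, syn-carbometalation fixes the E geometry as reliably as the Claisen chair does, and it joins the chosen route at 20.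
- Step economy: one coupling replaces steps 3 to 8, so this road is clearly ahead in step count, and that is conceded.
- Weak points: A3 is a benzylic chloride flanked by two donor oxygens on an electron-rich ring, so it ionizes and self-alkylates easily. Placing the chloromethyl group on C6 and not C8 needs the same symmetry device as the chosen plan. The Lewis-acidic alane, with residual trimethylalane, meets MOM acetals and a chromone that accepts methyl transfer.
- Comparison: the chosen plan grows the chain on a plain arene. All organometallic steps are finished before any electrophilic heterocycle or labile benzylic halide exists.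

**Alternative 3:** The cut is O1–C8a. An open-chain (S)-benzylic alcohol bearing an ortho aryl bromide on ring A is closed with CuI, 1,10-phenanthroline and Cs2CO3 to the 4-silyloxyflavan A5. Desilylation, oxidation at C4 and MOM removal follow.
- Merits: C2 comes from well-developed asymmetric ketone reduction or aldol chemistry and cannot open to a chalcone during closure, because C4 is not yet a ketone. In stereochemical security this road is better than conjugate arylation of an electron-rich chromone, and that is conceded.
- Weak points: the bromide cannot be introduced after the chain (electrophilic bromine attacks the alkenes), and before the chain it interferes with the lithiation chemistry. The aryl bromide is electron-rich and ortho-substituted, so copper-mediated C–O coupling is slow and needs heat and carbonate. C4 is carried as a mixture of epimers, and three steps follow the closure.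
- Comparison: the chosen plan has fewer steps after the ring is assembled, uses no halogen on ring A, and keeps a resolution-based fallback for C2.

Key step: step 6

Assumption: in step 16 the (S)-configured biaryl bisphosphine is taken to deliver the aryl group to the face of C2 that gives the 2S flavanone, by analogy with additions of arylrhodium complexes of (S)-biaryl bisphosphines to cyclic enones. If a trial run shows the opposite sense, the (R)-ligand is used and nothing else changes.

Commercial materials: 1, 4 (as a THF solution), 8 (as a THF solution), 10 and 21.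

## Steps

Step 1
Reactants: 1 phloroglucinol
Product: 2 5-(triisopropylsilyloxy)benzene-1,3-diol
Conditions: i-Pr3SiCl (1 equiv), 1 (3 equiv), imidazole, DMF, 0 °C to rt
Reagents that add atoms: chlorotriisopropylsilane, CC(C)[Si](Cl)(C(C)C)C(C)C
Why: Statistical monosilylation of a symmetric triol; the excess of 1 and the bulk of the silyl group should hold back a second silylation, and unreacted 1 stays in the aqueous washes.

Step 2
Reactants: 2 5-(triisopropylsilyloxy)benzene-1,3-diol
Product: 3 [3,5-bis(methoxymethoxy)phenoxy]triisopropylsilane
Conditions: MeOCH2Cl, i-Pr2NEt, CH2Cl2, 0 °C to rt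
Reagents that add atoms: chloromethyl methyl ether, COCCl
Why: MOM protection of both remaining phenols under amine base, which leaves the aryl silyl ether alone; the two MOM ethers are the directing groups for step 3.

Step 3
Reactants: 3 [3,5-bis(methoxymethoxy)phenoxy]triisopropylsilane; 4 ethylene oxide
Product: 6 2-[2,6-bis(methoxymethoxy)-4-(triisopropylsilyloxy)phenyl]ethanol, via aryllithium 5 (not isolated)
Conditions: n-BuLi, THF, 0 °C; then 4 (THF solution), −78 °C to rt; aq NH4Cl
Reagents that add atoms: none
Why: Directed ortho-metalation at the carbon flanked by both MOM ethers (the bulky silyloxy group directs only weakly), then SN2 opening of the epoxide by the aryllithium. The carbon attacked is para to the silyl ether and becomes C6.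

Step 4
Reactants: 6 2-[2,6-bis(methoxymethoxy)-4-(triisopropylsilyloxy)phenyl]ethanol
Product: 7 [2,6-bis(methoxymethoxy)-4-(triisopropylsilyloxy)phenyl]acetaldehyde
Conditions: Dess–Martin periodinane, NaHCO3, CH2Cl2, 0 °C to rt
Reagents that add atoms: none
Why: Dess–Martin oxidation of a primary alcohol under buffered conditions should stop at the aldehyde; the enolizable arylacetaldehyde is used crude and at once.

Step 5
Reactants: 7 [2,6-bis(methoxymethoxy)-4-(triisopropylsilyloxy)phenyl]acetaldehyde; 8 isopropenylmagnesium bromide
Product: 9 racemic 1-[2,6-bis(methoxymethoxy)-4-(triisopropylsilyloxy)phenyl]-3-methylbut-3-en-2-ol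
Conditions: 8, THF, −78 to −20 °C; aq NH4Cl
Reagents that add atoms: none
Why: Grignard 1,2-addition to the aldehyde at low temperature; the carbinol center is left racemic because step 6 destroys it.

Step 6
Reactants: 9 racemic 1-[2,6-bis(methoxymethoxy)-4-(triisopropylsilyloxy)phenyl]-3-methylbut-3-en-2-ol; 10 triethyl orthoacetate
Product: 12 ethyl (4E)-6-[2,6-bis(methoxymethoxy)-4-(triisopropylsilyloxy)phenyl]-4-methylhex-4-enoate, via mixed ketene acetal 11 (not isolated)
Conditions: 10 (excess, as solvent), EtCO2H (cat.), 135–140 °C, EtOH distilled off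
Reagents that add atoms: none
Why: Propionic acid catalyses exchange of the secondary alcohol of 9 into 10 and loss of a second ethanol, giving the mixed ketene acetal 11. Compound 11 rearranges in a concerted, suprafacial [3,3]-sigmatropic shift through a chair: the C2''–O bond breaks, the C4''–C5'' bond forms between the alkene terminus and the ketene acetal carbon, and the double bond moves to C2''=C3''. The closest known reaction type is the Johnson orthoester Claisen rearrangement of secondary 2-methylallylic alcohols to (E)-trisubstituted γ,δ-unsaturated esters, the classical chain extension of terpenoid synthesis. No ring is closed and no stereocenter is made; the carbinol center of 9 is consumed, which is why 9 can be racemic. The selectivity needed is E geometry at C2''=C3'': the arylmethyl group on the carbinol carbon sits equatorial in the chair, because in the axial position it would meet the ethoxy group of the ketene acetal in a 1,3-diaxial clash. The step also needs chemoselectivity: the weak carboxylic acid in anhydrous orthoester should leave the aryl MOM ethers and the silyl ether alone, and distilling off ethanol pulls the exchange forward. Formation of the ester carbonyl makes the rearrangement irreversible.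

Step 7
Reactants: 12 ethyl (4E)-6-[2,6-bis(methoxymethoxy)-4-(triisopropylsilyloxy)phenyl]-4-methylhex-4-enoate
Product: 13 (4E)-6-[2,6-bis(methoxymethoxy)-4-(triisopropylsilyloxy)phenyl]-4-methylhex-4-enal
Conditions: i-Bu2AlH, CH2Cl2, −78 °C; MeOH, aq potassium sodium tartrate
Reagents that add atoms: none
Why: Partial reduction of an ester by i-Bu2AlH at −78 °C, where the aluminium hemiacetal persists until work-up; ethers and the alkene are not touched.

Step 8
Reactants: 13 (4E)-6-[2,6-bis(methoxymethoxy)-4-(triisopropylsilyloxy)phenyl]-4-methylhex-4-enal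
Product: 14 {4-[(2E)-3,7-dimethylocta-2,6-dienyl]-3,5-bis(methoxymethoxy)phenoxy}triisopropylsilane
Conditions: i-PrPPh3I, n-BuLi, THF, 0 °C; then 13, −78 °C to rt
Reagents that add atoms: isopropyltriphenylphosphonium iodide, CC(C)[P+](c1ccccc1)(c1ccccc1)c1ccccc1.[I-]
Why: Wittig olefination with a non-stabilized ylide; the new C6''=C7'' alkene carries two identical methyl groups, so no geometry is at stake, and the E alkene from step 6 is not affected.

Step 9
Reactants: 14 {4-[(2E)-3,7-dimethylocta-2,6-dienyl]-3,5-bis(methoxymethoxy)phenoxy}triisopropylsilane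
Product: 15 4-[(2E)-3,7-dimethylocta-2,6-dienyl]-3,5-bis(methoxymethoxy)phenol
Conditions: Bu4NF, THF, 0 °C; aq NH4Cl
Reagents that add atoms: none
Why: Fluoride cleavage of the aryl silyl ether, driven by Si–F bond formation; MOM ethers are stable to fluoride, so only the oxygen that becomes O1 is set free.

Step 10
Reactants: 15 4-[(2E)-3,7-dimethylocta-2,6-dienyl]-3,5-bis(methoxymethoxy)phenol
Product: 16 3-[(2E)-3,7-dimethylocta-2,6-dienyl]-6-hydroxy-2,4-bis(methoxymethoxy)benzaldehyde
Conditions: MgCl2, Et3N, (CH2O)n, MeCN, reflux
Reagents that add atoms: paraformaldehyde (as formaldehyde), C=O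
Why: Magnesium-mediated ortho-formylation of a phenol (Casnati–Skattebøl): the magnesium phenoxide delivers formaldehyde to the ortho carbon and a second formaldehyde oxidizes the benzylic alkoxide by hydride transfer. The two ortho positions of 15 are equivalent, so one aldehyde should form, and the medium stays basic.

Step 11
Reactants: 16 3-[(2E)-3,7-dimethylocta-2,6-dienyl]-6-hydroxy-2,4-bis(methoxymethoxy)benzaldehyde
Product: 17 racemic 4-[(2E)-3,7-dimethylocta-2,6-dienyl]-2-(1-hydroxyprop-2-ynyl)-3,5-bis(methoxymethoxy)phenol
Conditions: HC≡CMgBr (excess), THF, 0 °C to rt; aq NH4Cl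
Reagents that add atoms: ethynylmagnesium bromide, C#C[Mg]Br
Why: Grignard addition of the acetylide to the aldehyde after the first equivalent has deprotonated the phenol; the racemic carbinol center is oxidized away in step 12.

Step 12
Reactants: 17 racemic 4-[(2E)-3,7-dimethylocta-2,6-dienyl]-2-(1-hydroxyprop-2-ynyl)-3,5-bis(methoxymethoxy)phenol
Product: 20 6-[(2E)-3,7-dimethylocta-2,6-dienyl]-5,7-bis(methoxymethoxy)-4H-chromen-4-one, via ynone 18 (not isolated), via enaminone 19 (not isolated)
Conditions: MnO2, CH2Cl2, rt; filter; then Et2NH, EtOH, rt to 50 °C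
Reagents that add atoms: none
Why: MnO2 oxidizes the benzylic–propargylic alcohol selectively, whereas hypervalent iodine oxidants would attack the electron-rich phenol. Diethylamine then adds to the terminal ynone, and the phenol closes ring C by 6-endo addition–elimination on the enaminone with loss of the amine, which excludes the 5-exo closure.

Step 13
Reactants: 21 5-bromo-2-hydroxy-3-methoxybenzaldehyde
Product: 22 5-bromo-3-methoxybenzene-1,2-diol
Conditions: H2O2 (30% aq), NaOH (aq), 0 °C to rt; then dil. HCl
Reagents that add atoms: hydrogen peroxide, OO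
Why: Dakin oxidation: hydroperoxide adds to the aldehyde, aryl migration gives the aryl formate, and hydrolysis leaves the catechol with bromine para to the central oxygen.

Step 14
Reactants: 22 5-bromo-3-methoxybenzene-1,2-diol
Product: 23 5-bromo-1-methoxy-2,3-bis(methoxymethoxy)benzene
Conditions: MeOCH2Cl, i-Pr2NEt, CH2Cl2, 0 to 40 °C
Reagents that add atoms: chloromethyl methyl ether, COCCl
Why: MOM protection of both catechol hydroxyls under amine base; the same group as on ring A is used so that one final step unmasks all four phenols.

Step 15
Reactants: 23 5-bromo-1-methoxy-2,3-bis(methoxymethoxy)benzene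
Product: 25 [3-methoxy-4,5-bis(methoxymethoxy)phenyl]boronic acid, via aryllithium 24 (not isolated)
Conditions: n-BuLi, THF, −78 °C; B(Oi-Pr)3, −78 °C to rt; aq NH4Cl
Reagents that add atoms: triisopropyl borate, CC(C)OB(OC(C)C)OC(C)C; water, O
Why: Bromine–lithium exchange at −78 °C, capture of the aryllithium by the borate and hydrolysis of the boronate on mild aqueous work-up, which the MOM ethers should survive.

Step 16
Reactants: 20 6-[(2E)-3,7-dimethylocta-2,6-dienyl]-5,7-bis(methoxymethoxy)-4H-chromen-4-one; 25 [3-methoxy-4,5-bis(methoxymethoxy)phenyl]boronic acid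
Product: 26 (2S)-6-[(2E)-3,7-dimethylocta-2,6-dienyl]-2-[3-methoxy-4,5-bis(methoxymethoxy)phenyl]-5,7-bis(methoxymethoxy)chroman-4-one
Conditions: 25 (3 equiv), [Rh(OH)(cod)]2 (cat.), (S)-2,2'-bis[bis(3,4,5-trifluorophenyl)phosphino]-6,6'-dimethoxybiphenyl (cat.), toluene/H2O, 30 °C
Reagents that add atoms: none
Why: Rhodium-catalysed asymmetric 1,4-addition of an arylboronic acid to a chromone (Hayashi–Miyaura type): transmetalation to an aryl complex of monovalent rhodium, face-selective insertion of the C2=C3 bond and protonolysis of the rhodium enolate by water. The electron-poor (S)-bisphosphine sets C2 as S and speeds insertion so that β-oxygen elimination to the chalcone should not compete. No base is present, and 26 has no free 5-OH, so the new center should hold.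

Step 17
Reactants: 26 (2S)-6-[(2E)-3,7-dimethylocta-2,6-dienyl]-2-[3-methoxy-4,5-bis(methoxymethoxy)phenyl]-5,7-bis(methoxymethoxy)chroman-4-one
Product: 27 (2S)-2-(3,4-dihydroxy-5-methoxyphenyl)-6-[(2E)-3,7-dimethylocta-2,6-dienyl]-5,7-dihydroxychroman-4-one
Conditions: 3 M aq HCl, MeOH, 40 °C
Reagents that add atoms: none
Why: Acid-catalysed acetal exchange of the four aryl MOM ethers with methanol; dilute acid at moderate temperature is chosen so that the trisubstituted alkenes are not protonated and C2, which epimerizes mainly under base, stays S.

## Compound list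

1 | phloroglucinol (benzene-1,3,5-triol) | Oc1cc(O)cc(O)c1 | starting material
2 | 5-(triisopropylsilyloxy)benzene-1,3-diol | CC(C)[Si](Oc1cc(O)cc(O)c1)(C(C)C)C(C)C | intermediate
3 | [3,5-bis(methoxymethoxy)phenoxy]triisopropylsilane | COCOc1cc(OCOC)cc(O[Si](C(C)C)(C(C)C)C(C)C)c1 | intermediate
4 | ethylene oxide | C1CO1 | starting material
5 | [2,6-bis(methoxymethoxy)-4-(triisopropylsilyloxy)phenyl]lithium | [Li]c1c(OCOC)cc(O[Si](C(C)C)(C(C)C)C(C)C)cc1OCOC | intermediate
6 | 2-[2,6-bis(methoxymethoxy)-4-(triisopropylsilyloxy)phenyl]ethanol | OCCc1c(OCOC)cc(O[Si](C(C)C)(C(C)C)C(C)C)cc1OCOC | intermediate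
7 | [2,6-bis(methoxymethoxy)-4-(triisopropylsilyloxy)phenyl]acetaldehyde | O=CCc1c(OCOC)cc(O[Si](C(C)C)(C(C)C)C(C)C)cc1OCOC | intermediate
8 | isopropenylmagnesium bromide | C=C(C)[Mg]Br | starting material
9 | racemic 1-[2,6-bis(methoxymethoxy)-4-(triisopropylsilyloxy)phenyl]-3-methylbut-3-en-2-ol | C=C(C)C(O)Cc1c(OCOC)cc(O[Si](C(C)C)(C(C)C)C(C)C)cc1OCOC | intermediate
10 | triethyl orthoacetate | CC(OCC)(OCC)OCC | starting material
11 | racemic {4-[2-(1-ethoxyvinyloxy)-3-methylbut-3-enyl]-3,5-bis(methoxymethoxy)phenoxy}triisopropylsilane (mixed ketene acetal) | C=C(OCC)OC(Cc1c(OCOC)cc(O[Si](C(C)C)(C(C)C)C(C)C)cc1OCOC)C(C)=C | intermediate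
12 | ethyl (4E)-6-[2,6-bis(methoxymethoxy)-4-(triisopropylsilyloxy)phenyl]-4-methylhex-4-enoate | CCOC(=O)CC/C(C)=C/Cc1c(OCOC)cc(O[Si](C(C)C)(C(C)C)C(C)C)cc1OCOC | intermediate
13 | (4E)-6-[2,6-bis(methoxymethoxy)-4-(triisopropylsilyloxy)phenyl]-4-methylhex-4-enal | O=CCC/C(C)=C/Cc1c(OCOC)cc(O[Si](C(C)C)(C(C)C)C(C)C)cc1OCOC | intermediate
14 | {4-[(2E)-3,7-dimethylocta-2,6-dienyl]-3,5-bis(methoxymethoxy)phenoxy}triisopropylsilane | CC(C)=CCC/C(C)=C/Cc1c(OCOC)cc(O[Si](C(C)C)(C(C)C)C(C)C)cc1OCOC | intermediate
15 | 4-[(2E)-3,7-dimethylocta-2,6-dienyl]-3,5-bis(methoxymethoxy)phenol | CC(C)=CCC/C(C)=C/Cc1c(OCOC)cc(O)cc1OCOC | intermediate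
16 | 3-[(2E)-3,7-dimethylocta-2,6-dienyl]-6-hydroxy-2,4-bis(methoxymethoxy)benzaldehyde | O=Cc1c(O)cc(OCOC)c(C/C=C(\C)CCC=C(C)C)c1OCOC | intermediate
17 | racemic 4-[(2E)-3,7-dimethylocta-2,6-dienyl]-2-(1-hydroxyprop-2-ynyl)-3,5-bis(methoxymethoxy)phenol | C#CC(O)c1c(O)cc(OCOC)c(C/C=C(\C)CCC=C(C)C)c1OCOC | intermediate
18 | 1-{3-[(2E)-3,7-dimethylocta-2,6-dienyl]-6-hydroxy-2,4-bis(methoxymethoxy)phenyl}prop-2-yn-1-one | C#CC(=O)c1c(O)cc(OCOC)c(C/C=C(\C)CCC=C(C)C)c1OCOC | intermediate
19 | (2E)-3-(diethylamino)-1-{3-[(2E)-3,7-dimethylocta-2,6-dienyl]-6-hydroxy-2,4-bis(methoxymethoxy)phenyl}prop-2-en-1-one | CCN(CC)/C=C/C(=O)c1c(O)cc(OCOC)c(C/C=C(\C)CCC=C(C)C)c1OCOC | intermediate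
20 | 6-[(2E)-3,7-dimethylocta-2,6-dienyl]-5,7-bis(methoxymethoxy)-4H-chromen-4-one | O=c1ccoc2cc(OCOC)c(C/C=C(\C)CCC=C(C)C)c(OCOC)c12 | intermediate
21 | 5-bromo-2-hydroxy-3-methoxybenzaldehyde | COc1cc(Br)cc(C=O)c1O | starting material
22 | 5-bromo-3-methoxybenzene-1,2-diol | COc1cc(Br)cc(O)c1O | intermediate
23 | 5-bromo-1-methoxy-2,3-bis(methoxymethoxy)benzene | COCOc1cc(Br)cc(OC)c1OCOC | intermediate
24 | [3-methoxy-4,5-bis(methoxymethoxy)phenyl]lithium | [Li]c1cc(OC)c(OCOC)c(OCOC)c1 | intermediate
25 | [3-methoxy-4,5-bis(methoxymethoxy)phenyl]boronic acid | COCOc1cc(B(O)O)cc(OC)c1OCOC | intermediate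
26 | (2S)-6-[(2E)-3,7-dimethylocta-2,6-dienyl]-2-[3-methoxy-4,5-bis(methoxymethoxy)phenyl]-5,7-bis(methoxymethoxy)chroman-4-one | COCOc1cc([C@@H]2CC(=O)c3c(cc(OCOC)c(C/C=C(\C)CCC=C(C)C)c3OCOC)O2)cc(OC)c1OCOC | intermediate
27 | (2S)-2-(3,4-dihydroxy-5-methoxyphenyl)-6-[(2E)-3,7-dimethylocta-2,6-dienyl]-5,7-dihydroxychroman-4-one | COc1cc([C@@H]2CC(=O)c3c(cc(O)c(C/C=C(\C)CCC=C(C)C)c3O)O2)cc(O)c1O | target

## Step count and risks

Total step count: 17. Longest linear sequence: 14 (steps 1 to 12, then 16 and 17); the ring B branch (steps 13 to 15) joins at step 16.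

**Step 6 (key step).** Exchange of the hindered secondary alcohol into the orthoester may be slow. Long heating with acid could then cleave MOM ethers by acetal exchange, dehydrate the allylic alcohol, or let a boat transition state erode the E selectivity. The fallback keeps the same C4''–C5'' bond formation but uses an amide acetal without acid. It sets out from 9: N,N-dimethylacetamide dimethyl acetal in refluxing xylene should give, through the same chair with the dimethylamino group in place of ethoxy, (4E)-6-[2,6-bis(methoxymethoxy)-4-(triisopropylsilyloxy)phenyl]-N,N,4-trimethylhex-4-enamide F1. Reduction of the tertiary amide with Cp2Zr(H)Cl in THF at rt then comes back to the route at aldehyde 13.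

**Step 16.** Insertion into the electron-rich chromone with its alkoxy group at C5 may be slow, so that protodeboronation uses up the electron-rich boronic acid first. β-Oxygen elimination from the rhodium enolate could also open ring C and erode the enantiomeric purity, or the facial selectivity could be poor. The fallback gives up catalytic asymmetric induction for a stronger nucleophile and a resolution. It sets out from 23 and 20:
- Magnesium in THF converts 23 into [3-methoxy-4,5-bis(methoxymethoxy)phenyl]magnesium bromide F2.
- Addition of F2 to 20 with CuBr·SMe2 (cat.) and Me3SiCl at −78 °C should give the silyl enol ether 6-[(2E)-3,7-dimethylocta-2,6-dienyl]-2-[3-methoxy-4,5-bis(methoxymethoxy)phenyl]-5,7-bis(methoxymethoxy)-4-(trimethylsilyloxy)-2H-chromene F3.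
- Aqueous work-up hydrolyses F3 to racemic 6-[(2E)-3,7-dimethylocta-2,6-dienyl]-2-[3-methoxy-4,5-bis(methoxymethoxy)phenyl]-5,7-bis(methoxymethoxy)chroman-4-one F4.
- Preparative HPLC on a cellulose carbamate chiral stationary phase separates the enantiomers, sets aside (2R)-6-[(2E)-3,7-dimethylocta-2,6-dienyl]-2-[3-methoxy-4,5-bis(methoxymethoxy)phenyl]-5,7-bis(methoxymethoxy)chroman-4-one F5 and comes back to the route at 26.

**Step 17.** The chain alkenes may be protonated, followed by cyclization onto the 5- or 7-hydroxyl or by addition of methanol. Configuration at C2 may be partly lost once the 5-OH is free, or the cleavage may stop short. The fallback replaces protic solvolysis by a two-stage transprotection. It sets out from 26: Et3SiOTf with 2,2'-bipyridyl in CH2Cl2 at 0 °C should exchange each aryl MOM ether for a silyl ether without Brønsted acid, giving (2S)-6-[(2E)-3,7-dimethylocta-2,6-dienyl]-2-[3-methoxy-4,5-bis(triethylsilyloxy)phenyl]-5,7-bis(triethylsilyloxy)chroman-4-one F6. Bu4NF buffered with acetic acid in THF at 0 °C then gives 27.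

**Step 12.** The unprotected terminal ynone may oligomerize by intermolecular conjugate addition before the amine is added, 5-exo closure may compete, or the enaminone may fail to close. The fallback avoids the ynone and sets out from 16:
- MeMgBr in THF gives racemic 4-[(2E)-3,7-dimethylocta-2,6-dienyl]-2-(1-hydroxyethyl)-3,5-bis(methoxymethoxy)phenol F7.
- MnO2 in CH2Cl2 gives 1-{3-[(2E)-3,7-dimethylocta-2,6-dienyl]-6-hydroxy-2,4-bis(methoxymethoxy)phenyl}ethanone F8.
- N,N-dimethylformamide dimethyl acetal in toluene at 90 °C gives (2E)-3-(dimethylamino)-1-{3-[(2E)-3,7-dimethylocta-2,6-dienyl]-6-hydroxy-2,4-bis(methoxymethoxy)phenyl}prop-2-en-1-one F9.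
- A catalytic amount of acetic acid in CH2Cl2 closes F9 with loss of dimethylamine and comes back to the route at 20.

**Step 5 (with step 4).** The basic Grignard reagent may enolize the arylacetaldehyde, leading to recovered aldehyde and aldol self-condensation, and the aldehyde may decompose on handling. The fallback avoids the aldehyde and sets out from 3:
- Lithiation as in step 3, then prenyl bromide with CuI (cat.), gives {3,5-bis(methoxymethoxy)-4-(3-methylbut-2-enyl)phenoxy}triisopropylsilane F10.
- mCPBA with NaHCO3 in CH2Cl2 at 0 °C gives racemic {4-[(3,3-dimethyloxiran-2-yl)methyl]-3,5-bis(methoxymethoxy)phenoxy}triisopropylsilane F11.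
- Al(Oi-Pr)3 in refluxing toluene opens the epoxide at its tertiary carbon with loss of a methyl proton and comes back to the route at 9.

## Further compounds

F1 | step 6 | (4E)-6-[2,6-bis(methoxymethoxy)-4-(triisopropylsilyloxy)phenyl]-N,N,4-trimethylhex-4-enamide | CN(C)C(=O)CC/C(C)=C/Cc1c(OCOC)cc(O[Si](C(C)C)(C(C)C)C(C)C)cc1OCOC
F2 | step 16 | [3-methoxy-4,5-bis(methoxymethoxy)phenyl]magnesium bromide | COCOc1cc([Mg]Br)cc(OC)c1OCOC
F3 | step 16 | racemic 6-[(2E)-3,7-dimethylocta-2,6-dienyl]-2-[3-methoxy-4,5-bis(methoxymethoxy)phenyl]-5,7-bis(methoxymethoxy)-4-(trimethylsilyloxy)-2H-chromene | COCOc1cc(C2C=C(O[Si](C)(C)C)c3c(cc(OCOC)c(C/C=C(\C)CCC=C(C)C)c3OCOC)O2)cc(OC)c1OCOC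
F4 | step 16 | racemic 6-[(2E)-3,7-dimethylocta-2,6-dienyl]-2-[3-methoxy-4,5-bis(methoxymethoxy)phenyl]-5,7-bis(methoxymethoxy)chroman-4-one | COCOc1cc(C2CC(=O)c3c(cc(OCOC)c(C/C=C(\C)CCC=C(C)C)c3OCOC)O2)cc(OC)c1OCOC
F5 | step 16 | (2R)-6-[(2E)-3,7-dimethylocta-2,6-dienyl]-2-[3-methoxy-4,5-bis(methoxymethoxy)phenyl]-5,7-bis(methoxymethoxy)chroman-4-one | COCOc1cc([C@H]2CC(=O)c3c(cc(OCOC)c(C/C=C(\C)CCC=C(C)C)c3OCOC)O2)cc(OC)c1OCOC
F6 | step 17 | (2S)-6-[(2E)-3,7-dimethylocta-2,6-dienyl]-2-[3-methoxy-4,5-bis(triethylsilyloxy)phenyl]-5,7-bis(triethylsilyloxy)chroman-4-one | CC[Si](CC)(CC)Oc1cc([C@@H]2CC(=O)c3c(cc(O[Si](CC)(CC)CC)c(C/C=C(\C)CCC=C(C)C)c3O[Si](CC)(CC)CC)O2)cc(OC)c1O[Si](CC)(CC)CC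
F7 | step 12 | racemic 4-[(2E)-3,7-dimethylocta-2,6-dienyl]-2-(1-hydroxyethyl)-3,5-bis(methoxymethoxy)phenol | CC(O)c1c(O)cc(OCOC)c(C/C=C(\C)CCC=C(C)C)c1OCOC
F8 | step 12 | 1-{3-[(2E)-3,7-dimethylocta-2,6-dienyl]-6-hydroxy-2,4-bis(methoxymethoxy)phenyl}ethanone | CC(=O)c1c(O)cc(OCOC)c(C/C=C(\C)CCC=C(C)C)c1OCOC
F9 | step 12 | (2E)-3-(dimethylamino)-1-{3-[(2E)-3,7-dimethylocta-2,6-dienyl]-6-hydroxy-2,4-bis(methoxymethoxy)phenyl}prop-2-en-1-one | CN(C)/C=C/C(=O)c1c(O)cc(OCOC)c(C/C=C(\C)CCC=C(C)C)c1OCOC
F10 | step 5 | {3,5-bis(methoxymethoxy)-4-(3-methylbut-2-enyl)phenoxy}triisopropylsilane | CC(C)=CCc1c(OCOC)cc(O[Si](C(C)C)(C(C)C)C(C)C)cc1OCOC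
F11 | step 5 | racemic {4-[(3,3-dimethyloxiran-2-yl)methyl]-3,5-bis(methoxymethoxy)phenoxy}triisopropylsilane | CC1(C)OC1Cc1c(OCOC)cc(O[Si](C(C)C)(C(C)C)C(C)C)cc1OCOC
A1 | alternative 1 | (2S)-6-[(2E)-3,7-dimethylocta-2,6-dienyl]-5,7-dihydroxy-2-[3-methoxy-4,5-bis(methoxymethoxy)phenyl]chroman-4-one | COCOc1cc([C@@H]2CC(=O)c3c(cc(O)c(C/C=C(\C)CCC=C(C)C)c3O)O2)cc(OC)c1OCOC
A2 | alternative 2 | 6-[(2E)-3,7-dimethylocta-2,6-dienyl]-5,7-bis(methoxymethoxy)-4H-chromen-4-one | O=c1ccoc2cc(OCOC)c(C/C=C(\C)CCC=C(C)C)c(OCOC)c12
A3 | alternative 2 | 6-(chloromethyl)-5,7-bis(methoxymethoxy)-4H-chromen-4-one | O=c1ccoc2cc(OCOC)c(CCl)c(OCOC)c12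
A4 | alternative 2 | [(1E)-2,6-dimethylhepta-1,5-dienyl]dimethylalane | C[Al](C)/C=C(\C)CCC=C(C)C
A5 | alternative 3 | (2S)-4-(tert-butyldimethylsilyloxy)-6-[(2E)-3,7-dimethylocta-2,6-dienyl]-5,7-bis(methoxymethoxy)-2-[3-methoxy-4,5-bis(methoxymethoxy)phenyl]chroman | COCOc1cc2c(c(OCOC)c1C/C=C(\C)CCC=C(C)C)C(O[Si](C)(C)C(C)(C)C)C[C@@H](c1cc(OC)c(OCOC)c(OCOC)c1)O2
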